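The chain is cut between its CH2 carbon and the methyl-bearing methine carbon attached to C2 of the furan ring. This methine carbon and the furan C2=C3 bond form a latent allyl unit. An (R)-1-(benzofuran-2-yl)ethyl carbonate should therefore ionise with zerovalent palladium to an η3 complex. The partner is a lithium boronate whose boron carries the chromen-6-yl ring and an isopropenyl group. Attack of the isopropenyl CH2 on the η3 complex makes the CH2–CH bond and drives the chromenyl ring from boron to carbon. Two C–C bonds, the fully substituted carbon and both stereocentres thus arise in one operation. Stereoretentive C–B oxidation and desilylation finish the synthesis.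

Key step: step 6

Assumption: in step 6 the boronate is taken to attack the η3 complex on the face opposite palladium, so that the (R)-carbonate gives the (S)-methine centre, and the BINAP enantiomer matched to the required alkene face is chosen by trial.

Step 1
Reactants: 1 4-bromo-3-methoxyphenol; 2 3-methylbut-2-enal
Product: 3 6-bromo-7-methoxy-2,2-dimethyl-2H-chromene
Conditions: PhB(OH)2 (1 equiv), AcOH, toluene, reflux, Dean–Stark
Reagents that add atoms: none
Why: Boronic-acid-templated ortho-hydroxyalkylation of the phenol gives a benzodioxaborin that collapses to an ortho-quinone methide, and its oxa-6π electrocyclisation closes the 2H-pyran ring at the open position para to the methoxy group, the other ortho position being crowded between two oxygen substituents.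

Step 2
Reactants: 4 1-(2,4-dihydroxyphenyl)ethanone
Product: 5 1-(2,4-dihydroxy-5-iodophenyl)ethanone
Conditions: ICl, AcOH, rt
Reagents that add atoms: iodine monochloride, ClI
Why: Electrophilic aromatic iodination should take C5, which is ortho to the 4-OH and para to the 2-OH and less crowded than C3 between the two hydroxyl groups.

Step 3
Reactants: 5 1-(2,4-dihydroxy-5-iodophenyl)ethanone; 6 (R)-but-3-yn-2-ol
Product: 8 1-{6-hydroxy-2-[(1R)-1-hydroxyethyl]-1-benzofuran-5-yl}ethanone, via alkynylphenol 7 (not isolated)
Conditions: PdCl2(PPh3)2 (cat.), CuI (cat.), Et3N, DMF, 60 °C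
Reagents that add atoms: none
Why: Sonogashira coupling followed in the same flask by 5-endo-dig cycloisomerisation of the ortho-alkynylphenol builds the furan ring from the 4-OH, and the carbinol centre of 6 is not touched, so it stays (R).

Step 4
Reactants: 8 1-{6-hydroxy-2-[(1R)-1-hydroxyethyl]-1-benzofuran-5-yl}ethanone
Product: 9 1-{2-[(1R)-1-hydroxyethyl]-6-(triisopropylsilyloxy)-1-benzofuran-5-yl}ethanone
Conditions: NaH (1.0 equiv), THF–DMF, 0 °C; TIPSCl, 0 °C to rt
Reagents that add atoms: triisopropylsilyl chloride, CC(C)[Si](Cl)(C(C)C)C(C)C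
Why: Chemoselective O-silylation, in which one equivalent of NaH removes only the phenolic proton and the phenoxide takes up the bulky silyl chloride while the neutral secondary alcohol stays free.

Step 5
Reactants: 9 1-{2-[(1R)-1-hydroxyethyl]-6-(triisopropylsilyloxy)-1-benzofuran-5-yl}ethanone
Product: 10 (1R)-1-[5-acetyl-6-(triisopropylsilyloxy)-1-benzofuran-2-yl]ethyl methyl carbonate
Conditions: ClCO2Me, pyridine, CH2Cl2, 0 °C
Reagents that add atoms: methyl chloroformate, COC(=O)Cl
Why: O-Acylation with a chloroformate turns the alcohol into a leaving group for palladium without breaking the C–O bond, so the (R) configuration is kept.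

Step 6
Reactants: 3 6-bromo-7-methoxy-2,2-dimethyl-2H-chromene; 11 2-isopropenyl-4,4,5,5-tetramethyl-1,3,2-dioxaborolane; 10 (1R)-1-[5-acetyl-6-(triisopropylsilyloxy)-1-benzofuran-2-yl]ethyl methyl carbonate
Product: 14 1-{2-[(2S,4R)-4-(7-methoxy-2,2-dimethyl-2H-chromen-6-yl)-4-(4,4,5,5-tetramethyl-1,3,2-dioxaborolan-2-yl)pentan-2-yl]-6-(triisopropylsilyloxy)-1-benzofuran-5-yl}ethanone, via chromenyllithium 12 (not isolated), via lithium boronate 13 (not isolated)
Conditions: 3, n-BuLi, THF, −78 °C; 11 (1.1 equiv), −78 °C to rt; 10, Pd2(dba)3 (2.5 mol%), BINAP (6 mol%, the enantiomer that gives the (R) boron-bearing centre of 14), THF, rt to 40 °C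
Reagents that add atoms: none
Why: Proposed new method: zerovalent palladium ionises carbonate 10 with inversion to a cationic η3 complex that spans the side-chain methine carbon and C2–C3 of the furan ring, the isopropenyl CH2 of boronate 13 attacks the methine carbon on the face opposite palladium, and as this CH2–CH bond forms the chromen-6-yl group shifts from boron to the adjacent carbon antiperiplanar to the incoming electrophile (1,2-metalate rearrangement). The closest known reaction types are the iridium π-allyl-triggered allylation/1,2-metalate shift of alkenyl boronates with 1,3-diastereocontrol, the palladium/BINAP π-allyl-triggered shift of indol-2-yl boronates and the palladium-catalysed substitution of secondary benzylic carbonates through η3-benzyl complexes; what is new is an η3-benzyl-type electrophile as the trigger. No ring is closed. The methine centre (S) follows from double inversion, that is net retention of the C–O configuration taken from (R)-but-3-yn-2-ol, and the boron-bearing centre (R) is set by the choice of alkene face in an open transition state in which the bulky boronate turns away from the benzofuran plane and the BINAP aryl groups, the aryl group being delivered anti to the new bond. The step needs attack at the exocyclic carbon rather than at furan C3 (secured by rearomatisation of the furan ring), outer-sphere capture rather than aryl transfer to palladium (the chelating ligand leaves no free site on the cationic complex) and substitution faster than β-hydride loss from the methyl group (the boronate is a strong π-nucleophile present in full concentration). The aryl ketone and the silyl ether of 10 should be inert to the boronate, which carries no free organolithium because 11 is used in slight excess.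

Step 7
Reactants: 14 the tertiary boronic ester from step 6
Product: 15 1-{2-[(2S,4S)-4-hydroxy-4-(7-methoxy-2,2-dimethyl-2H-chromen-6-yl)pentan-2-yl]-6-(triisopropylsilyloxy)-1-benzofuran-5-yl}ethanone
Conditions: NaBO3·4H2O, THF–H2O, rt
Reagents that add atoms: sodium perborate tetrahydrate NaBO3·4H2O, [Na+].[Na+].O[B-]1(O)OO[B-](O)(O)OO1
Why: Oxidation of a boronic ester by hydroperoxide addition to boron and 1,2-shift of the tertiary carbon from boron to oxygen runs with retention (the descriptor changes from R to S only because oxygen outranks the carbon substituents), and the mildly basic perborate should spare the aryl silyl ether, the ketone and the chromene alkene.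

Step 8
Reactants: 15 the silyl-protected tertiary alcohol from step 7
Product: 16 1-{6-hydroxy-2-[(2S,4S)-4-hydroxy-4-(7-methoxy-2,2-dimethyl-2H-chromen-6-yl)pentan-2-yl]-1-benzofuran-5-yl}ethanone (CNP0233723.1)
Conditions: TBAF, AcOH, THF, 0 °C
Reagents that add atoms: none
Why: Fluoride-induced cleavage of the aryl silyl ether under acetic acid buffering is mild enough for the ionisation-prone tertiary benzylic alcohol, and it is placed after step 7 because fluoride would protodeboronate 14.

Compound list
1 | 4-bromo-3-methoxyphenol | COc1cc(O)ccc1Br | starting material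
2 | 3-methylbut-2-enal | CC(C)=CC=O | starting material
3 | 6-bromo-7-methoxy-2,2-dimethyl-2H-chromene | COc1cc2c(cc1Br)C=CC(C)(C)O2 | intermediate
4 | 1-(2,4-dihydroxyphenyl)ethanone | CC(=O)c1ccc(O)cc1O | starting material
5 | 1-(2,4-dihydroxy-5-iodophenyl)ethanone | CC(=O)c1cc(I)c(O)cc1O | intermediate
6 | (R)-but-3-yn-2-ol | C#C[C@@H](C)O | starting material
7 | 1-{2,4-dihydroxy-5-[(3R)-3-hydroxybut-1-yn-1-yl]phenyl}ethanone (not isolated) | CC(=O)c1cc(C#C[C@@H](C)O)c(O)cc1O | intermediate
8 | 1-{6-hydroxy-2-[(1R)-1-hydroxyethyl]-1-benzofuran-5-yl}ethanone | O[C@H](C)c1cc2cc(C(C)=O)c(O)cc2o1 | intermediate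
9 | 1-{2-[(1R)-1-hydroxyethyl]-6-(triisopropylsilyloxy)-1-benzofuran-5-yl}ethanone | O[C@H](C)c1cc2cc(C(C)=O)c(O[Si](C(C)C)(C(C)C)C(C)C)cc2o1 | intermediate
10 | (1R)-1-[5-acetyl-6-(triisopropylsilyloxy)-1-benzofuran-2-yl]ethyl methyl carbonate | COC(=O)O[C@H](C)c1cc2cc(C(C)=O)c(O[Si](C(C)C)(C(C)C)C(C)C)cc2o1 | intermediate
11 | 2-isopropenyl-4,4,5,5-tetramethyl-1,3,2-dioxaborolane | C=C(C)B1OC(C)(C)C(C)(C)O1 | starting material
12 | (7-methoxy-2,2-dimethyl-2H-chromen-6-yl)lithium (not isolated) | COc1cc2c(cc1[Li])C=CC(C)(C)O2 | intermediate
13 | lithium isopropenyl(7-methoxy-2,2-dimethyl-2H-chromen-6-yl)(pinacolato)borate (not isolated) | [Li+].COc1cc2c(cc1[B-]1(C(C)=C)OC(C)(C)C(C)(C)O1)C=CC(C)(C)O2 | intermediate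
14 | 1-{2-[(2S,4R)-4-(7-methoxy-2,2-dimethyl-2H-chromen-6-yl)-4-(4,4,5,5-tetramethyl-1,3,2-dioxaborolan-2-yl)pentan-2-yl]-6-(triisopropylsilyloxy)-1-benzofuran-5-yl}ethanone | COc1cc2c(cc1[C@@](C)(B1OC(C)(C)C(C)(C)O1)C[C@H](C)c1cc3cc(C(C)=O)c(O[Si](C(C)C)(C(C)C)C(C)C)cc3o1)C=CC(C)(C)O2 | intermediate
15 | 1-{2-[(2S,4S)-4-hydroxy-4-(7-methoxy-2,2-dimethyl-2H-chromen-6-yl)pentan-2-yl]-6-(triisopropylsilyloxy)-1-benzofuran-5-yl}ethanone | COc1cc2c(cc1[C@@](C)(O)C[C@H](C)c1cc3cc(C(C)=O)c(O[Si](C(C)C)(C(C)C)C(C)C)cc3o1)C=CC(C)(C)O2 | intermediate
16 | 1-{6-hydroxy-2-[(2S,4S)-4-hydroxy-4-(7-methoxy-2,2-dimethyl-2H-chromen-6-yl)pentan-2-yl]-1-benzofuran-5-yl}ethanone | COc1cc2c(cc1[C@@](C)(O)C[C@H](C)c1cc3cc(C(C)=O)c(O)cc3o1)C=CC(C)(C)O2 | target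

Total step count: 8. Longest linear sequence: 7 steps (steps 2 to 8).

Steps most likely to fail

Step 6.
- **What may go wrong:** the union may fail through β-hydride elimination in the benzyl–palladium complex to a 2-vinylbenzofuran. It may also fail through erosion of configuration by exchange between palladium centres, aryl transfer from boron to palladium, or poor facial selectivity at the alkene.
- **Fallback:** it uses known chemistry, sets out from 9 and from boronate 13 (made from 3 and 11 as in step 6), and comes back at 15.
- Oxidation of 9 with MnO2 would give the 2,5-diacetylbenzofuran F1.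
- Deprotonation with KN(SiMe3)2 under equilibrating conditions should select the more acidic 2-acetyl group, because the 5-acetyl group is deactivated by two oxygen donors. PhNTf2 would then give the enol triflate F2.
- The established enantioselective conjunctive cross-coupling of α-substituted alkenyl boronates (Pd(OAc)2, MandyPhos ligand Fe[C5H3(PPh2)(CH(NMe2)Ph)]2, THF, 60 °C) would join 13 and F2. It forms the same CH2–C bond at the sp2 level together with the aryl shift. It should give the alkenyl tertiary boronic ester F3, with the boron-bearing centre under ligand control.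
- NaBO3·4H2O would give the homoallylic alcohol F4.
- Asymmetric hydrogenation of the terminal 1,1-disubstituted alkene of F4 ([Ir(cod)((S)-tBu-PHOX)]BArF, H2 1 bar, CH2Cl2) would be stopped after one equivalent of hydrogen, so that the more hindered chromene alkene is left. This sets the methine centre and gives 15.

Step 2.
- **What may go wrong:** iodination may go to C3 between the two hydroxyl groups or run on to di-iodination.
- **Fallback:** it sets out from 4 and comes back at 5, and it steers the regiochemistry with a protecting group.
- Selective acetylation of the free 4-OH (Ac2O, pyridine; the chelated 2-OH stays) would give the monoacetate F5.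
- In F5 the 2-OH is the only strong donor, so iodination (NIS, cat. TFA, MeCN) should go para to it, at the uncrowded C5, to give the iodo acetate F6.
- Methanolysis (K2CO3, MeOH) returns 5.

Step 1.
- **What may go wrong:** hydroxyalkylation of the bromine-deactivated phenol may be slow, and self-condensation of the enal may take over.
- **Fallback:** it sets out from 1 and comes back at 3, and it replaces C-hydroxyalkylation by O-alkylation and a sigmatropic shift.
- Alkylation with 3-chloro-3-methylbut-1-yne (CuCl2 cat., DBU, MeCN, 0 °C) would give the aryl dimethylpropargyl ether F7.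
- Heating in N,N-diethylaniline at about 190 °C should trigger aromatic propargyl Claisen rearrangement, 1,5-hydrogen shift and oxa-6π electrocyclisation to 3.

Further compounds
F1 | step 6 | 1,1'-[6-(triisopropylsilyloxy)-1-benzofuran-2,5-diyl]diethanone | CC(=O)c1cc2cc(C(C)=O)c(O[Si](C(C)C)(C(C)C)C(C)C)cc2o1
F2 | step 6 | 1-[5-acetyl-6-(triisopropylsilyloxy)-1-benzofuran-2-yl]ethenyl trifluoromethanesulfonate | C=C(OS(=O)(=O)C(F)(F)F)c1cc2cc(C(C)=O)c(O[Si](C(C)C)(C(C)C)C(C)C)cc2o1
F3 | step 6 | 1-{2-[(4R)-4-(7-methoxy-2,2-dimethyl-2H-chromen-6-yl)-4-(4,4,5,5-tetramethyl-1,3,2-dioxaborolan-2-yl)pent-1-en-2-yl]-6-(triisopropylsilyloxy)-1-benzofuran-5-yl}ethanone | COc1cc2c(cc1[C@@](C)(B1OC(C)(C)C(C)(C)O1)CC(=C)c1cc3cc(C(C)=O)c(O[Si](C(C)C)(C(C)C)C(C)C)cc3o1)C=CC(C)(C)O2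
F4 | step 6 | 1-{2-[(4S)-4-hydroxy-4-(7-methoxy-2,2-dimethyl-2H-chromen-6-yl)pent-1-en-2-yl]-6-(triisopropylsilyloxy)-1-benzofuran-5-yl}ethanone | COc1cc2c(cc1[C@@](C)(O)CC(=C)c1cc3cc(C(C)=O)c(O[Si](C(C)C)(C(C)C)C(C)C)cc3o1)C=CC(C)(C)O2
F5 | step 2 | 4-acetyl-3-hydroxyphenyl acetate | CC(=O)Oc1ccc(C(C)=O)c(O)c1
F6 | step 2 | 4-acetyl-5-hydroxy-2-iodophenyl acetate | CC(=O)Oc1cc(O)c(C(C)=O)cc1I
F7 | step 1 | 1-bromo-2-methoxy-4-[(2-methylbut-3-yn-2-yl)oxy]benzene | COc1cc(OC(C)(C)C#C)ccc1Br
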